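All runs come from a simulation with made-up constants, and the scatter is random.

55.0 % is where I start: the partner ceiling, the part of the left-handed and right-handed substrate together that the partner charged to the flask can turn over at one partner per substrate.

| flask | left-handed substrate | right-handed substrate | partner | precatalyst | remark | time |
|---|---|---|---|---|---|---|
| north-west | 10 mM | 10 mM | 1.1 equiv | 0.5 mol% | run made earlier |  |
| south-east | 40 mM | 40 mM | 1.1 equiv | 0.5 mol% | run made earlier |  |
| flask | 20 mM | 20 mM | 1.10 equiv | 0.5 mol% |  | 2.5 min |

| run | time / min | left-handed substrate / % | right-handed substrate / % | left-handed product / % |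
|---|---|---|---|---|
| north-west | 0.500 | 44.5 | 48.0 | 8.1 |
| north-west | 1.00 | 38.9 | 41.6 | 18.8 |
| north-west | 1.50 | 36.2 | 37.3 | 26.4 |
| north-west | 2.00 | 34.0 | 35.4 | 30.2 |
| north-west | 2.50 | 32.3 | 33.4 | 33.3 |
| south-east | 0.500 | 29.0 | 34.7 | 35.6 |
| south-east | 1.00 | 30.6 | 30.6 | 39.1 |
| south-east | 1.50 | 29.7 | 30.2 | 39.2 |
| south-east | 2.00 | 29.7 | 30.4 | 39.4 |
| south-east | 2.50 | 30.2 | 29.5 | 39.5 |

(each reading ± 0.3 percentage points)

- catalyst is single-handed; left-handed substrate and right-handed substrate are mirror images of each other, charged as a racemate, each of them at the stated concentration
- candidate steps: partner + catalyst + right-handed substrate -> catalyst + right-handed product; left-handed substrate <-> right-handed substrate; 2 partner -> homo dimer; partner + catalyst + left-handed substrate -> catalyst + left-handed product; precatalyst -> catalyst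
- an excess is the difference of the two amounts in percent of their sum
- an excess is below zero if the other one leads

- part of the left-handed substrate and right-handed substrate charged together that has reacted at 2.5 min
- excess of left-handed product over right-handed product in the product at 2.5 min
- excess of right-handed substrate over left-handed substrate among what is left of the two at 2.5 min

At the end of the south-east run the two substrates read level, 30.2 % and 29.5 %. Yet the left-handed substrate stands 19.8 % below its charge, less than the 39.5 % of left-handed product. So I treat the substrates as one pool, which makes partner the limiting reagent and the ceiling my bound from above.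

That bound is loose. The south-east run reads 40.3 % reacted at its last reading, and the candidate steps give partner one other road, homo dimer, which I take to go with partner squared. The flask has half the south-east charges, so I expect its product road to compete worse, and 40.3 % becomes my tighter upper bound. The north-west run has half the flask's charges and reads 34.3 % reacted at 2.5 min, less than the south-east run, so I take that reading as my lower bound.

The forecast says c 38.8 %, between my bounds, with a range of 37 % to 40.5 %, eP 97 % and eS 0.4 %, holding that “partner is lost to homo dimer”. I commit to the bracket, not to that number.

The flask gives c 39.4 %, eP 97.5 % and eS 0.0490 %: the forecast is right on each within the tolerance, and c lies inside my bracket.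

    partner + catalyst + right-handed substrate → catalyst + right-handed product (k = 530 M⁻² s⁻¹)
    left-handed substrate ⇌ right-handed substrate (k = 0.0660 s⁻¹)
    2 partner → homo dimer (k = 0.420 M⁻¹ s⁻¹)
    partner + catalyst + left-handed substrate → catalyst + left-handed product (k = 46000 M⁻² s⁻¹)
    precatalyst → catalyst (k = 0.0260 s⁻¹)

In the flask, c is 71.6 % of the ceiling. The neighbouring flask, with 0.280 equiv of partner and the rest held, has a ceiling of 14.0 %. It reaches c 12.8 %, below the low end of the forecast's range for the flask; that is 91.4 % of its own ceiling, a larger share than in the flask, with 0.0088 % of its partner left at 2.50 min.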